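In a one-step world the starting material would become target and the yield would be a matter of the clock, but this flask has a side exit and a solid as well.

    crystals ⇌ target, rate k1*(cs1 - [target]) while solid is left; crystals form when [target] > cs1 (cs1 = 0.22 M, k1 = 1.0 s⁻¹)
    starting material + catalyst → catalyst + target (k2 = 20 M⁻¹ s⁻¹)
    starting material → side product (k3 = 7.5 × 10⁻⁴ s⁻¹)

starting material 0.50 M; catalyst 0.31 mM; time 4.0 min

- winter: doubling the dissolution coefficient of step 1, all else as stated
- autumn: doubling the solubility in step 1, all else as stated
- dusk: doubling the amount of catalyst, all else as stated

- for target the crystals are counted in
- as a solid, counted per litre of solution: crystals
- run time (flask): 4.0 min

- target and crystals together at 4.0 min, in percent of the starting material charged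
- concentration of target in solution at 1.0 min, in percent of saturation
- the change that raises the amount of target and crystals together at 4.0 min, in percent of the starting material charged most ("none" if none brings more than 2 percentage points) (winter / autumn / dusk / none)
- amount of target and crystals together at 4.0 min, in percent of the starting material charged, after autumn

I ask first where the flask must end, then how fast it gets there. The catalyst comes back out of its step, so the starting material in the flask faces two pseudo-first-order exits, 0.00620 s⁻¹ towards target and 7.5 × 10⁻⁴ s⁻¹ towards side product. The first is faster, and the selectivity gives target a share of 89.2% of whatever is consumed. The two constants together consume 81.1% of the charge by 4.0 min. The product of the two, 72.4%, I call the reach: the share going to target times the part of the charge consumed by a given time.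

The crystals step neither takes starting material nor gives it, and target and crystals are counted together. So I expect target and crystals together in the autumn flask to come level with target and crystals together in the flask, since solubility stands in neither exit. The dissolution coefficient stands in neither exit either, so I expect the same of the winter flask. The dusk flask differs in the exits themselves, and its reach is 90.3%, a gain of 18 percentage points, which is more than the margin. At 1.0 min the reach of the flask is 30.4% of the charge, less than the 44.0% of the charge that saturation holds. I therefore expect no solid then, and a solution at 69.1% of saturation.

The forecast gives 72.4%, 69.1%, dusk and 72.4%, holding that “crystallisation just moves material between dissolved and solid forms”.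

The flask gives 72.4% against a reach of 72.4%, with 69.1% of saturation at 1.0 min and 72.4% after autumn. The best change is dusk, which gains 18 points, while winter and autumn gain 0 points and 0 points. A neighbour flask charged with 7.7 × 10⁻⁵ M of catalyst has a share of 67.2% and consumes 42.3%, so its reach is 28.4%. That neighbour flask ends at 28.4%, with crystals at 0% and 58% of its starting material still there.

The numbers are assumed; no experiment stands behind them.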